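**Retrosynthetic overview**
- Feature: on ring A, the ring oxygen O1 (on C8a) and the prenyl carbon C1'' (on C8) sit on adjacent carbons next to the C7 oxygen. That is the pattern left when a nucleophile and then an electrophile add across a C8–C8a aryne (a 3-alkoxybenzyne).
- Endgame: C4=O from a 1,3-dithiane; the 7-O-(1,1-dimethylallyl) ether from the 7-OH by Pd allylation; the 7-OH from a SEM ether.
- Key disconnection: O1–C8a and C8–C1'' together, back to an open-chain (S)-carbinol carrying a 2-fluoroaryl dithiane, plus prenyl bromide. Ring C (the pyran ring) is the only ring formed; rings A and B are bought.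
- The carbinol comes from the lithiated 2-aryl-1,3-dithiane and (R)-styrene oxide (C3–C4 bond; C2 stereocentre bought). The dithiane comes from 2-fluoro-4-hydroxybenzaldehyde.

Key step: step 4

Assumption: tert-butyl 2-methylbut-3-en-2-yl carbonate (step 6) is taken as a catalogue reagent. Atom numbers follow the flavanone skeleton (O1, C2, C3, C4, C4a, C5–C8, C8a; prenyl C1''). The target is the (2S)-flavanone.

**Step 1**
Reactants: 1 2-fluoro-4-hydroxybenzaldehyde; 2 propane-1,3-dithiol
Product: 3 4-(1,3-dithian-2-yl)-3-fluorophenol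
Conditions: BF3·OEt2 (0.5 equiv), AcOH/CH2Cl2, 0 °C → rt
Reagents that add atoms: none
Why: Lewis-acid dithioacetalisation of the aldehyde, done on the free phenol so that no acid-labile acetal protecting group is exposed to BF3 and thiol.

**Step 2**
Reactants: 3 4-(1,3-dithian-2-yl)-3-fluorophenol
Product: 4 2-{2-fluoro-4-[2-(trimethylsilyl)ethoxymethoxy]phenyl}-1,3-dithiane
Conditions: NaH (1.1 equiv), THF, 0 °C; SEMCl (1.1 equiv), 0 °C → rt
Reagents that add atoms: 2-(trimethylsilyl)ethoxymethyl chloride (SEMCl), C[Si](C)(C)CCOCCl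
Why: Williamson-type O-alkylation of the sodium phenoxide by the chloromethyl ether; NaH does not touch the far less acidic dithiane C2–H, and the SEM ether later serves as ortho-directing group and as a fluoride-removable mask.

**Step 3**
Reactants: 4 2-{2-fluoro-4-[2-(trimethylsilyl)ethoxymethoxy]phenyl}-1,3-dithiane; 5 (R)-styrene oxide
Product: 8 (S)-2-{2-[2-fluoro-4-(2-trimethylsilylethoxymethoxy)phenyl]-1,3-dithian-2-yl}-1-phenylethanol, via 2-lithiodithiane 6 (not isolated), via lithium alkoxide 7 (not isolated)
Conditions: n-BuLi (1.0 equiv), THF, −78 °C, 30 min; 5 (1.2 equiv), −78 → 0 °C; aq. NH4Cl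
Reagents that add atoms: none
Why: Corey–Seebach umpolung, in which the 2-aryl-dithiane C–H (much more acidic than any arene C–H, so an aryllithium formed kinetically at −78 °C should hand its lithium over to it) is lithiated and the bulky anion opens the epoxide by SN2 at the CH2 terminus; the C–O stereocentre is not touched, so the (R)-epoxide gives the (S)-carbinol (the descriptor changes only through CIP priorities).

**Step 4**
Reactants: 8 (S)-2-{2-[2-fluoro-4-(2-trimethylsilylethoxymethoxy)phenyl]-1,3-dithian-2-yl}-1-phenylethanol; 9 prenyl bromide (1-bromo-3-methylbut-2-ene)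
Product: 14 (S)-8-(3-methylbut-2-enyl)-2-phenyl-7-[2-(trimethylsilyl)ethoxymethoxy]spiro[chromane-4,2'-[1,3]dithiane], via dilithio species 10 (not isolated), via aryne alkoxide 11 (not isolated), via 8-lithio spirochroman 12 (not isolated), via 8-cuprio spirochroman 13 (not isolated)
Conditions: n-BuLi (2.05 equiv), THF (0.03 M), −78 °C, 2 h; −78 → −10 °C; CuBr·SMe2 (1.1 equiv), −78 → −40 °C; 9 (1.5 equiv), −40 °C → rt
Reagents that add atoms: none
Why: Proposed new method: the first equivalent of n-BuLi gives the lithium alkoxide and the second removes the arene proton flanked by fluorine and the SEM ether (both direct to it), and on warming the 2-fluoroaryllithium 10 loses LiF to give the C8–C8a aryne 11, a 3-alkoxybenzyne. The tethered alkoxide adds in the ring plane to C8a in a 6-exo closure of the pyran ring (O1–C8a); attack at C8 would need a meta-bridged ring, and the polarisation of a 3-alkoxyaryne likewise puts the nucleophile on C8a and the charge on C8 next to the SEM oxygen. The resulting 2,6-dialkoxyaryllithium 12 is transmetalated to copper (13) and allylated by prenyl bromide at its primary carbon, which forms C8–C1''. The closest known reaction types are anionic cyclisations of alkoxide- or amide-tethered benzynes made from lithiated fluoroarenes (chromans, indolines) with electrophile capture of the new aryllithium, and the copper-mediated prenylation of ortho-lithiated aryl acetals. No stereocentre is formed, and C2 is carried through unchanged because only its O–H bond reacts. The step needs site-selective lithiation and intramolecular rather than intermolecular capture of the aryne; these are secured by the F/OSEM pair, the exact base charge (no butyllithium left on warming), the dithiane mask at C4 and dilution.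

**Step 5**
Reactants: 14 (S)-8-(3-methylbut-2-enyl)-2-phenyl-7-[2-(trimethylsilyl)ethoxymethoxy]spiro[chromane-4,2'-[1,3]dithiane]
Product: 15 (S)-8-(3-methylbut-2-enyl)-2-phenylspiro[chromane-4,2'-[1,3]dithian]-7-ol
Conditions: TBAF (5 equiv), THF/DMPU, 60 °C; aq. NH4Cl
Reagents that add atoms: none
Why: Fluoride-induced SEM cleavage (attack at silicon, then loss of ethene and formaldehyde to the phenoxide); with C4 still a dithioketal there is no enolisable carbonyl, so the basic medium cannot open the pyran ring by E1cB and C2 should keep its configuration.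

**Step 6**
Reactants: 15 (S)-8-(3-methylbut-2-enyl)-2-phenylspiro[chromane-4,2'-[1,3]dithian]-7-ol
Product: 16 (S)-7-(2-methylbut-3-en-2-yloxy)-8-(3-methylbut-2-enyl)-2-phenylspiro[chromane-4,2'-[1,3]dithiane]
Conditions: Pd(PPh3)4 (10 mol%), tert-butyl 2-methylbut-3-en-2-yl carbonate (2 equiv), THF, 0 °C → rt
Reagents that add atoms: tert-butyl 2-methylbut-3-en-2-yl carbonate, C=CC(C)(C)OC(=O)OC(C)(C)C
Why: Tsuji–Trost O-allylation, in which ionisation of the tertiary carbonate gives a 1,1-dimethyl-π-allyl palladium complex and tert-butoxide, the phenol is deprotonated, and the phenoxide attacks the more substituted allyl terminus to give the tertiary (reverse-prenyl) ether as the kinetic product under neutral conditions at low temperature.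

**Step 7**
Reactants: 16 (S)-7-(2-methylbut-3-en-2-yloxy)-8-(3-methylbut-2-enyl)-2-phenylspiro[chromane-4,2'-[1,3]dithiane]
Product: 17 griffinone C, (S)-7-(2-methylbut-3-en-2-yloxy)-8-(3-methylbut-2-enyl)-2-phenylchroman-4-one
Conditions: MeI (20 equiv), CaCO3 (5 equiv), MeCN/H2O 9:1, 35 °C, dark
Reagents that add atoms: water, O
Why: Alkylative dithioketal hydrolysis, in which S-methylation turns sulfur into a leaving group and the thionium ion (stabilised by O1 and the 7-alkoxy group) is captured by water; CaCO3 keeps the medium near neutral and the temperature stays well below that of an aromatic Claisen rearrangement, so the tertiary allyl ether, the prenyl group and the base-sensitive C2 centre should survive.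

**Compound list**
1 | 2-fluoro-4-hydroxybenzaldehyde | O=Cc1ccc(O)cc1F | starting material
2 | propane-1,3-dithiol | SCCCS | starting material
3 | 4-(1,3-dithian-2-yl)-3-fluorophenol | Oc1ccc(C2SCCCS2)c(F)c1 | intermediate
4 | 2-{2-fluoro-4-[2-(trimethylsilyl)ethoxymethoxy]phenyl}-1,3-dithiane | C[Si](C)(C)CCOCOc1ccc(C2SCCCS2)c(F)c1 | intermediate
5 | (R)-styrene oxide | C1O[C@@H]1c1ccccc1 | starting material
6 | 2-lithio-2-{2-fluoro-4-[2-(trimethylsilyl)ethoxymethoxy]phenyl}-1,3-dithiane | C[Si](C)(C)CCOCOc1ccc(C2([Li])SCCCS2)c(F)c1 | intermediate (not isolated)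
7 | lithium (S)-alkoxide of 8 | [Li]O[C@H](c1ccccc1)CC1(c2ccc(OCOCC[Si](C)(C)C)cc2F)SCCCS1 | intermediate (not isolated)
8 | (S)-2-{2-[2-fluoro-4-(2-trimethylsilylethoxymethoxy)phenyl]-1,3-dithian-2-yl}-1-phenylethanol | O[C@H](c1ccccc1)CC1(c2ccc(OCOCC[Si](C)(C)C)cc2F)SCCCS1 | intermediate
9 | prenyl bromide (1-bromo-3-methylbut-2-ene) | CC(C)=CCBr | starting material
10 | dilithio species: lithium (S)-alkoxide of 8, lithiated at the arene carbon between F and the SEM ether | [Li]O[C@H](c1ccccc1)CC1(c2ccc(OCOCC[Si](C)(C)C)c([Li])c2F)SCCCS1 | intermediate (not isolated)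
11 | aryne alkoxide: lithium (S)-alkoxide carrying the C8–C8a aryne (3-alkoxybenzyne) | [Li]O[C@H](c1ccccc1)CC1(C2=CC=C(OCOCC[Si](C)(C)C)C#C2)SCCCS1 | intermediate (not isolated)
12 | (S)-8-lithio-2-phenyl-7-[2-(trimethylsilyl)ethoxymethoxy]spiro[chromane-4,2'-[1,3]dithiane] | C[Si](C)(C)CCOCOc1ccc2c(c1[Li])O[C@H](c1ccccc1)CC21SCCCS1 | intermediate (not isolated)
13 | (S)-8-cuprio-2-phenyl-7-[2-(trimethylsilyl)ethoxymethoxy]spiro[chromane-4,2'-[1,3]dithiane] | C[Si](C)(C)CCOCOc1ccc2c(c1[Cu])O[C@H](c1ccccc1)CC21SCCCS1 | intermediate (not isolated)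
14 | (S)-8-(3-methylbut-2-enyl)-2-phenyl-7-[2-(trimethylsilyl)ethoxymethoxy]spiro[chromane-4,2'-[1,3]dithiane] | C[Si](C)(C)CCOCOc1ccc2c(c1CC=C(C)C)O[C@H](c1ccccc1)CC21SCCCS1 | intermediate
15 | (S)-8-(3-methylbut-2-enyl)-2-phenylspiro[chromane-4,2'-[1,3]dithian]-7-ol | Oc1ccc2c(c1CC=C(C)C)O[C@H](c1ccccc1)CC21SCCCS1 | intermediate
16 | (S)-7-(2-methylbut-3-en-2-yloxy)-8-(3-methylbut-2-enyl)-2-phenylspiro[chromane-4,2'-[1,3]dithiane] | C=CC(C)(C)Oc1ccc2c(c1CC=C(C)C)O[C@H](c1ccccc1)CC21SCCCS1 | intermediate
17 | griffinone C, (S)-7-(2-methylbut-3-en-2-yloxy)-8-(3-methylbut-2-enyl)-2-phenylchroman-4-one | C=CC(C)(C)Oc1ccc2c(c1CC=C(C)C)O[C@H](c1ccccc1)CC2=O | target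

**Step count**
Total steps: 7. Longest linear sequence: 7 steps (1 → 17).

**Steps most likely to fail**

1. Step 4 (aryne relay). The aryne may be consumed intermolecularly (by residual butyllithium or by aryllithium 10) faster than the tethered alkoxide closes the ring. The lithiation may also stay incomplete, or the C8 anion may be protonated before allylation. Fallback, setting out from 8 and using only known reaction types: ring closure and prenylation are separated and the aryne is avoided. Heating the sodium alkoxide of 8 (NaH, DMF, about 100 °C) should close the pyran ring by intramolecular SNAr on the aryl fluoride, which the meta SEM ether does not deactivate. This gives (S)-2-phenyl-7-[2-(trimethylsilyl)ethoxymethoxy]spiro[chromane-4,2'-[1,3]dithiane] F1. Directed ortho-lithiation of F1 at C8, the position between O1 and the SEM oxygen (n-BuLi, THF, −20 °C), then gives 12, where the fallback comes back to the route. CuBr·SMe2 and 9 then lead to 14 as in step 4.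

2. Step 6 (Pd O-tert-prenylation). The dithiane sulfur atoms may deactivate the catalyst, the hindered ortho-prenyl phenoxide may react slowly, or palladium may isomerise the tertiary ether to the linear prenyl ether. Fallback, setting out from 15: the tertiary ether is built without a transition metal. O-Alkylation with ethyl 2-bromo-2-methylpropanoate (Cs2CO3, DMF, 60 °C) should give ethyl 2-methyl-2-{[(S)-8-(3-methylbut-2-enyl)-2-phenylspiro[chromane-4,2'-[1,3]dithian]-7-yl]oxy}propanoate F2. Partial reduction (DIBAL-H, CH2Cl2, −78 °C) gives 2-methyl-2-{[(S)-8-(3-methylbut-2-enyl)-2-phenylspiro[chromane-4,2'-[1,3]dithian]-7-yl]oxy}propanal F3. Wittig methylenation (Ph3PCH3Br, KHMDS, THF, 0 °C) then comes back to the route at 16.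

3. Step 7 (dithiane hydrolysis). The tertiary allyl ether may ionise or undergo Claisen migration to C6 during the alkylative hydrolysis, or the hydrolysis may stall at the low temperature that this ether demands. Fallback, setting out from 15: the order of the last two operations is reversed, so that the fragile ether is made last. Hydrolysis of the dithiane of 15 (MeI, CaCO3, aq. MeCN, which may now be warmed to about 50 °C) should give (S)-7-hydroxy-8-(3-methylbut-2-enyl)-2-phenylchroman-4-one F4. Pd-catalysed O-tert-prenylation of F4 with the same carbonate (Pd(PPh3)4, THF, 0 °C), now on a sulfur-free substrate and buffered by the acidic 7-hydroxyl, comes back to the route at 17.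

**Further compounds**
F1 | step 4 | (S)-2-phenyl-7-[2-(trimethylsilyl)ethoxymethoxy]spiro[chromane-4,2'-[1,3]dithiane] | C[Si](C)(C)CCOCOc1ccc2c(c1)O[C@H](c1ccccc1)CC21SCCCS1
F2 | step 6 | ethyl 2-methyl-2-{[(S)-8-(3-methylbut-2-enyl)-2-phenylspiro[chromane-4,2'-[1,3]dithian]-7-yl]oxy}propanoate | CCOC(=O)C(C)(C)Oc1ccc2c(c1CC=C(C)C)O[C@H](c1ccccc1)CC21SCCCS1
F3 | step 6 | 2-methyl-2-{[(S)-8-(3-methylbut-2-enyl)-2-phenylspiro[chromane-4,2'-[1,3]dithian]-7-yl]oxy}propanal | O=CC(C)(C)Oc1ccc2c(c1CC=C(C)C)O[C@H](c1ccccc1)CC21SCCCS1
F4 | step 7 | (S)-7-hydroxy-8-(3-methylbut-2-enyl)-2-phenylchroman-4-one | Oc1ccc2c(c1CC=C(C)C)O[C@H](c1ccccc1)CC2=O
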